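Time in these runs reads better as a share of the charge. By 1.50 h the cedar run has made target at 65.3 mM h⁻¹ and the alder run at 60.0 mM h⁻¹, so early formation looks zero-order in the charge, with a mean of 62.7 mM h⁻¹.

in all of them: gas 42 mM (held)
- cedar: solid substrate 0.20 M; run made earlier
- alder: solid substrate 0.45 M; run made earlier
- flask: solid substrate 0.30 M; time 50 h

| run | time / h | target / % |
|---|---|---|
| cedar | 0.833 | 26 |
| cedar | 1.50 | 49 |
| cedar | 3.00 | 51 |
| cedar | 6.00 | 41 |
| cedar | 15.0 | 40 |
| cedar | 30.0 | 42 |
| cedar | 60.0 | 40 |
| alder | 0.833 | 15 |
| alder | 1.50 | 20 |
| alder | 3.00 | 39 |
| alder | 6.00 | 41 |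
| alder | 15.0 | 41 |
| alder | 30.0 | 43 |
| alder | 60.0 | 39 |

(standard deviation of a reading: 2 percentage points)

- solid, in amounts per volume of the solution: solid substrate
- the analysis behind the earlier runs scatters by 2 percentage points, standard deviation
- at the start none of the solid substrate is in solution
- at the start none of the gas is in solution

- the moment within 50 h at which there is most target
- the amount of target, in percent of the solid substrate charged, at that time

I fold rate, time and charge into one number, the delivered share: rate times time over charge, and one minus it is what is still to come. The cedar run has climbed to 49% at share 0.470 with no fall yet in its readings, and the alder run reads level at 41% by share 0.836. I therefore take the midpoint, 0.653, as the delivered share at the top of target.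

Is one number enough? On the rise, yes: alder at 3.00 h has share 0.418 and reads 39%, near the 41.8% that this share gives. Past the top, no: cedar at 3.00 h, share 0.940, reads 51%, while alder at 6.00 h, share 0.836, reads 41%. That gap of 10 percentage points is wider than a scatter of 2 points, so the share does not place these two readings, and the one earlier on the clock stands higher. For this flask I reckon the top at 3.12 h, and the top share scaled by alder's ratio of reading to share on the rise gives a best of 60.9%.

The forecast, finding early formation "independent of charge", gives 52% at 2.8 h. The flask gives 57.3% at 3.00 h.

    solid substrate ⇌ dissolved substrate, rate k1*(cs1 - [dissolved substrate]) while solid is left; crystals form when [dissolved substrate] > cs1 (solubility = 0.0890 M, k = 3.20 × 10⁻⁴ s⁻¹)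
    dissolved substrate + coupling partner → target (k = 0.650 M⁻¹ s⁻¹)
    2 dissolved substrate → side product (k = 0.450 M⁻¹ s⁻¹)
    gas ⇌ coupling partner, rate k4*(csat - [coupling partner]) (kL = 0.00120 s⁻¹)
    target ⇌ isomer of the product (K = 1.20, k = 1.30 × 10⁻⁴ s⁻¹)

The neighbouring flask holds 0.51 M of solid substrate and is otherwise unchanged. The same reckoning, with the same rate and the same delivered share at the top, places its top at 5.31 h, later on the clock than this flask's 3.00 h. Its best is 51.2%, below this flask's 57.3%. At 50.0 h it holds 40.3% target and 48.3% isomer of the product.

Readings and results are simulated from invented constants.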